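The ten-membered carbocycle is disconnected at C7–C8. O8 and the C12 lactone carbonyl are 1,4-related, a dissonant pairing, so C8 (aldehyde) and C7 (β-carbon of a C6 butenolide) are both electrophilic and have to be united reductively. One SmI2 step converts the aldehyde into a ketyl that attacks C7, closing the carbocycle onto the existing five-membered lactone ring and setting C7 and C8. The precursor is an open-chain (6S)-butenolide bearing the C4=C5 alkene, the C1=C10 enoate, a C15 PMB ether, a C9 TBS ether drawn from D-malate and a C8 aldehyde made immediately before use.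

Key step: step 15

Remark: atom numbers are the germacranolide numbers of the target (C1–C10 ring, C11–C13 lactone carbons, C14 ester carbon, C15 hydroxymethyl carbon).
Remark: O15 is masked as a PMB ether and O9 as a TBS ether, so each later unmasking (primary TBS, TES, secondary TBS, PMB) is orthogonal.
Assumption: (S,S)-ProPhenol is taken to deliver the 6R carbinol in step 11; the sense is checked by Mosher ester analysis of 20 and the antipodal ligand is used if it proves opposite.

Step 1
Reactants: 1 dimethyl (R)-malate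
Product: 2 methyl (R)-3,4-dihydroxybutanoate
Conditions: BH3·SMe2 (1.05 equiv), NaBH4 (5 mol%), THF, 0 °C to rt; MeOH quench
Reagents that add atoms: none
Why: Hydroxyl-directed borane reduction of an α-hydroxy ester (borane bound at the C9 hydroxyl and activated by catalytic NaBH4 reduces only the neighbouring ester), so the distal ester survives and C9 is taken unchanged from the chiral pool.

Step 2
Reactants: 2 methyl (R)-3,4-dihydroxybutanoate
Product: 3 methyl (R)-3,4-bis(tert-butyldimethylsilyloxy)butanoate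
Conditions: TBSCl (2.5 equiv), imidazole, DMF, 0 °C to rt
Reagents that add atoms: tert-butyldimethylsilyl chloride, CC(C)(C)[Si](C)(C)Cl
Why: Standard imidazole-promoted silyl ether formation; the primary hydroxyl is capped first, which prevents lactonisation, and no stereocentre is touched.

Step 3
Reactants: 4 but-2-yne-1,4-diol
Product: 5 4-[(4-methoxybenzyl)oxy]but-2-yn-1-ol
Conditions: NaH (1.0 equiv), 4 (3 equiv), PMBCl (1 equiv), Bu4NI (cat.), THF/DMF, 0 °C to rt
Reagents that add atoms: 4-methoxybenzyl chloride, COc1ccc(CCl)cc1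
Why: Williamson etherification of the monoalkoxide; the excess of diol keeps dialkylation low and is washed out with water.

Step 4
Reactants: 5 4-[(4-methoxybenzyl)oxy]but-2-yn-1-ol
Product: 7 (Z)-3-iodo-4-[(4-methoxybenzyl)oxy]but-2-en-1-ol, via alkenylaluminate 6 (not isolated)
Conditions: NaAlH2(OCH2CH2OMe)2 (Red-Al, 1.5 equiv), THF, 0 °C; then I2, THF, −78 °C to 0 °C
Reagents that add atoms: iodine, II
Why: Hydroxyl-directed trans-hydroalumination of a 2-alkyn-1-ol (hydride to C5, aluminium to C4 in a five-membered oxaaluminacycle) and iodinolysis with retention, the established route to (Z)-3-iodo-2-alken-1-ols; it fixes the C4=C5 geometry with the future C3 position cis to C6, and the low temperature should keep the aluminate from expelling the allylic ether as an allene.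

Step 5
Reactants: 7 (Z)-3-iodo-4-[(4-methoxybenzyl)oxy]but-2-en-1-ol; 8 acrolein diethyl acetal
Product: 10 (E)-6,6-diethoxy-3-{[(4-methoxybenzyl)oxy]methyl}hex-2-en-1-ol, via B-alkyl-9-BBN 9 (not isolated)
Conditions: 8, 9-BBN, THF, rt; then 7, PdCl2(dppf) (5 mol%), AsPh3, Cs2CO3, DMF/H2O, rt
Reagents that add atoms: none
Why: B-alkyl Suzuki–Miyaura coupling: 9-BBN hydroborates 8 at its CH2 terminus and the alkyl group is transferred to the alkenyl iodide with retention, so C3 ends cis to C6; the free allylic alcohol, the acetal and the PMB ether tolerate the aqueous base.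

Step 6
Reactants: 10 (E)-6,6-diethoxy-3-{[(4-methoxybenzyl)oxy]methyl}hex-2-en-1-ol
Product: 11 (E)-6-hydroxy-4-{[(4-methoxybenzyl)oxy]methyl}hex-4-enal
Conditions: PPTS (10 mol%), acetone/H2O (9:1), 40 °C
Reagents that add atoms: water, O
Why: Acid-catalysed hydrolysis of an acyclic acetal under pyridinium catalysis, which leaves the PMB ether, the allylic alcohol and the alkene geometry alone.

Step 7
Reactants: 11 (E)-6-hydroxy-4-{[(4-methoxybenzyl)oxy]methyl}hex-4-enal; 3 methyl (R)-3,4-bis(tert-butyldimethylsilyloxy)butanoate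
Product: 13 methyl (3R)-3,4-bis(tert-butyldimethylsilyloxy)-2-[(E)-1,6-dihydroxy-4-{[(4-methoxybenzyl)oxy]methyl}hex-4-en-1-yl]butanoate (epimers at C1 and C10), via ester lithium enolate 12 (not isolated)
Conditions: 3 (2.3 equiv), LiN(iPr)2 (2.2 equiv), THF, −78 °C; then 11, −78 °C; NH4Cl (aq)
Reagents that add atoms: none
Why: Aldol addition of a preformed lithium ester enolate to an unhindered aldehyde at −78 °C, where β-siloxy ester enolates do not yet eliminate; one equivalent of enolate is spent on the free hydroxyl (that ester is recovered), and the new centres at C1 and C10 disappear in step 8.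

Step 8
Reactants: 13 aldol diol
Product: 15 methyl (2E,6E)-8-acetoxy-2-[(1R)-1,2-bis(tert-butyldimethylsilyloxy)ethyl]-6-{[(4-methoxybenzyl)oxy]methyl}octa-2,6-dienoate, via diacetate 14 (not isolated)
Conditions: Ac2O (4 equiv), Et3N, DMAP (cat.), CH2Cl2, 0 °C to rt; then DBU (4 equiv), 40 °C
Reagents that add atoms: acetic anhydride, CC(=O)OC(C)=O
Why: Aldol dehydration by acetylation and E1cB elimination: DBU removes the C10 proton and the ester enolate expels acetate from C1 (a far better leaving group than the C9 siloxide), which is expected to favour the E enoate with C2 trans to the ester, while the O6 acetate serves as a protecting group.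

Step 9
Reactants: 15 acetate enoate
Product: 16 methyl (2E,6E)-2-[(1R)-1,2-bis(tert-butyldimethylsilyloxy)ethyl]-8-hydroxy-6-{[(4-methoxybenzyl)oxy]methyl}octa-2,6-dienoate
Conditions: K2CO3 (0.3 equiv), MeOH, 0 °C
Reagents that add atoms: none
Why: Base-catalysed transesterification removes the allylic acetate; the conjugated methyl ester is degenerate toward methoxide and the silyl ethers are stable.

Step 10
Reactants: 16 allylic alcohol
Product: 17 methyl (2E,6E)-2-[(1R)-1,2-bis(tert-butyldimethylsilyloxy)ethyl]-6-{[(4-methoxybenzyl)oxy]methyl}-8-oxoocta-2,6-dienoate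
Conditions: MnO2 (15 equiv), CH2Cl2, rt
Reagents that add atoms: none
Why: MnO2 oxidises only the allylic alcohol, under neutral conditions that should preserve the C4=C5 geometry.

Step 11
Reactants: 17 enal; 18 methyl propiolate
Product: 20 dimethyl (4R,5E,9E)-10-[(1R)-1,2-bis(tert-butyldimethylsilyloxy)ethyl]-4-hydroxy-6-{[(4-methoxybenzyl)oxy]methyl}undeca-5,9-dien-2-ynedioate, via zinc alkynylide 19 (not isolated)
Conditions: (S,S)-ProPhenol (20 mol%), Ph3PO (40 mol%), ZnMe2 (3 equiv), 18 (3 equiv), toluene, 0 °C to 4 °C; then 17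
Reagents that add atoms: none
Why: Zinc–ProPhenol catalysed asymmetric alkynylation of an enal: the dinuclear zinc complex binds aldehyde and alkynylzinc and delivers the alkyne to one carbonyl face, setting C6 (R) by catalyst control; esters, silyl ethers and the PMB ether are inert to ZnMe2.

Step 12
Reactants: 20 γ-hydroxy ynoate
Product: 22 methyl (2E,6E)-2-[(1R)-1,2-bis(tert-butyldimethylsilyloxy)ethyl]-6-{[(4-methoxybenzyl)oxy]methyl}-7-[(2S)-5-oxo-2,5-dihydrofuran-2-yl]hepta-2,6-dienoate, via (Z)-hydroxy enoate 21 (not isolated)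
Conditions: H2 (1 atm), Pd/CaCO3 poisoned with Pb(OAc)2 (Lindlar catalyst), quinoline, EtOAc, rt; then PPTS (cat.), CH2Cl2, rt
Reagents that add atoms: none
Why: Lindlar semi-hydrogenation of the ynoate gives the (Z)-γ-hydroxy enoate, which lactonises onto the C6 hydroxyl to the butenolide; the trisubstituted alkenes are not reduced and no bond at C6 changes.

Step 13
Reactants: 22 butenolide bis-silyl ether
Product: 23 methyl (2E,6E)-2-[(1R)-1-(tert-butyldimethylsilyloxy)-2-hydroxyethyl]-6-{[(4-methoxybenzyl)oxy]methyl}-7-[(2S)-5-oxo-2,5-dihydrofuran-2-yl]hepta-2,6-dienoate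
Conditions: HF·pyridine, pyridine, THF, 0 °C
Reagents that add atoms: none
Why: Buffered HF·pyridine cleaves a primary TBS ether much faster than the hindered secondary one at O9, and the acidic medium avoids silyl migration and epimerisation of the base-sensitive butenolide.

Step 14
Reactants: 23 primary alcohol
Product: 24 methyl (2E,6E)-2-[(1R)-1-(tert-butyldimethylsilyloxy)-2-oxoethyl]-6-{[(4-methoxybenzyl)oxy]methyl}-7-[(2S)-5-oxo-2,5-dihydrofuran-2-yl]hepta-2,6-dienoate
Conditions: Dess–Martin periodinane (1.5 equiv), NaHCO3, CH2Cl2, 0 °C; used at once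
Reagents that add atoms: none
Why: Dess–Martin oxidation under bicarbonate buffer gives the α-siloxy aldehyde without a base able to epimerise C9 (α to the aldehyde and allylic) or C6, and the crude aldehyde goes straight into step 15.

Step 15
Reactants: 24 butenolide aldehyde
Product: 25 ten-membered hydroxy lactone (O8 free; O9 TBS ether; C15 PMB ether; trans-fused saturated lactone; 6R 7R 8S 9R)
Conditions: SmI2 (3 equiv, 0.1 M in THF), t-BuOH (3 equiv), THF, 24 added over 6 h to 0.002 M, −78 °C to −20 °C; NH4Cl (aq) at −78 °C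
Reagents that add atoms: none
Why: Proposed new method: SmI2 (divalent samarium) reduces the C8 aldehyde reversibly to a samarium ketyl whose carbon radical adds to C7 of the butenolide, the C11 radical next to the lactone carbonyl takes a second electron to give the trivalent samarium enolate, and t-BuOH protonates it at C11, so C7–C8 is the only skeletal bond formed; the closest known chemistry is the SmI2 ketyl–olefin cyclisation of aldehydes onto unsaturated esters and lactones, established for five- to eight-membered rings, and the intermolecular ketyl addition to butenolides. The ten-membered carbocycle closes in the 10-exo-trig mode (C11 stays outside the new ring), helped by the two cis ring alkenes that fold the chain. C7 is controlled by C6: C3 is cis to C6 on the C4=C5 alkene, so allylic 1,3-strain keeps H6 in the alkene plane and leads the tether over the H6 face of the butenolide, which gives the trans-fused lactone (H6 anti to H7). C8 is controlled by C9: with the bulky, poorly chelating O9 TBS ether the ketyl should react through a Felkin–Anh arrangement with the C9–O bond anti to the forming bond, which places O8 cis to O9 on the ring. The step needs ketyl formation at the aldehyde in preference to reduction of the butenolide or the C14 enoate, which the easier reduction of an aldehyde and the absence of HMPA should secure, and ring closure in preference to pinacol coupling, which slow addition at 0.002 M should secure. The cold buffered quench limits attack of the O8 samarium alkoxide on the C12 or C14 carbonyl.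

Step 16
Reactants: 25 hydroxy lactone
Product: 26 O8 triethylsilyl ether of 25
Conditions: TESOTf (1.5 equiv), 2,6-lutidine, CH2Cl2, −78 °C
Reagents that add atoms: triethylsilyl triflate, CC[Si](CC)(CC)OS(=O)(=O)C(F)(F)F
Why: Silylation of a hindered secondary alcohol with the silyl triflate; it caps O8 so that no alkoxide can attack the C12 or C14 carbonyl during the enolate chemistry.

Step 17
Reactants: 26 O8 triethylsilyl ether
Product: 30 α-methylene lactone (C11=C13; O8 TES; O9 TBS; C15 PMB ether), via lactone lithium enolate 27 (not isolated), via Mannich base 28 (not isolated), via trimethylammonium iodide 29 (not isolated)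
Conditions: LiN(iPr)2 (1.2 equiv), THF, −78 °C; CH2=NMe2+ I− (3 equiv), −78 °C to 0 °C; then MeI, CH2Cl2/MeOH, rt; then NaHCO3 (aq), CH2Cl2, rt
Reagents that add atoms: N,N-dimethylmethyleneiminium iodide (Eschenmoser's salt), C=[N+](C)C.[I-]
Why: Lactone α-methylenation by the Mannich–elimination sequence: kinetic deprotonation at C11 (the only sp3 C–H α to a carbonyl), aminomethylation, N-methylation and E1cB loss of trimethylamine give the exocyclic alkene, with C7 untouched.

Step 18
Reactants: 30 α-methylene lactone TES ether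
Product: 31 α-methylene lactone with free O8 hydroxyl (O9 TBS; C15 PMB ether)
Conditions: PPTS (0.2 equiv), MeOH/CH2Cl2, 0 °C to rt
Reagents that add atoms: none
Why: Acid-catalysed methanolysis removes a triethylsilyl ether far faster than the secondary TBS ether, and the PMB ether and the methylene lactone are stable to pyridinium acid.

Step 19
Reactants: 31 C8 alcohol
Product: 32 O8 methacrylate (O9 TBS; C15 PMB ether)
Conditions: methacrylic anhydride (3 equiv), DMAP (1 equiv), Et3N, CH2Cl2, 0 °C to rt
Reagents that add atoms: methacrylic anhydride, CC(=C)C(=O)OC(=O)C(C)=C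
Why: DMAP-catalysed acyl transfer (Steglich-type acylation) to the C8 alcohol under neutral amine conditions that should not open or migrate the lactone.

Step 20
Reactants: 32 O8 methacrylate
Product: 33 C9 alcohol (O8 methacrylate; C15 PMB ether)
Conditions: HF·pyridine, THF, 0 °C to rt
Reagents that add atoms: none
Why: Fluoride cleavage of the remaining silyl ether under acidic HF·pyridine, which avoids the basic conditions that promote acyl migration from O8 to O9 or conjugate addition to the methylene lactone; the PMB ether is inert.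

Step 21
Reactants: 33 C9 alcohol
Product: 34 O9 acetate (O8 methacrylate; C15 PMB ether)
Conditions: Ac2O, pyridine, DMAP (cat.), CH2Cl2, 0 °C
Reagents that add atoms: acetic anhydride, CC(=O)OC(C)=O
Why: Standard acetylation of the C9 alcohol, run on the crude alcohol so that the neighbouring methacrylate has no time to migrate.

Step 22
Reactants: 34 PMB ether
Product: 35 target CNP0179134.4
Conditions: DDQ (1.3 equiv), CH2Cl2/pH 7 buffer (10:1), 0 °C
Reagents that add atoms: none
Why: Oxidative PMB cleavage by DDQ through the benzylic oxocarbenium ion and its hydrolysis; the esters, the methylene lactone and the alkenes are inert, and a short buffered reaction at 0 °C should spare the liberated allylic alcohol.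

Compound list
1 | dimethyl (R)-malate | COC(=O)C[C@@H](O)C(=O)OC | starting material
2 | methyl (R)-3,4-dihydroxybutanoate | COC(=O)C[C@@H](O)CO | intermediate
3 | methyl (R)-3,4-bis(tert-butyldimethylsilyloxy)butanoate | COC(=O)C[C@@H](O[Si](C)(C)C(C)(C)C)CO[Si](C)(C)C(C)(C)C | intermediate
4 | but-2-yne-1,4-diol | OCC#CCO | starting material
5 | 4-[(4-methoxybenzyl)oxy]but-2-yn-1-ol | OCC#CCOCc1ccc(OC)cc1 | intermediate
6 | sodium alkenylaluminate (five-membered oxaaluminacycle, Al on C4, two 2-methoxyethoxy ligands) | [Na+].COCCO[Al-]1(OCCOC)OC/C=C1/COCc2ccc(OC)cc2 | intermediate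
7 | (Z)-3-iodo-4-[(4-methoxybenzyl)oxy]but-2-en-1-ol | OC/C=C(/COCc1ccc(OC)cc1)I | intermediate
8 | acrolein diethyl acetal (3,3-diethoxyprop-1-ene) | C=CC(OCC)OCC | starting material
9 | B-(3,3-diethoxypropyl)-9-borabicyclo[3.3.1]nonane | CCOC(CCB1C2CCCC1CCC2)OCC | intermediate
10 | (E)-6,6-diethoxy-3-{[(4-methoxybenzyl)oxy]methyl}hex-2-en-1-ol | OC/C=C(/COCc1ccc(OC)cc1)CCC(OCC)OCC | intermediate
11 | (E)-6-hydroxy-4-{[(4-methoxybenzyl)oxy]methyl}hex-4-enal | OC/C=C(/COCc1ccc(OC)cc1)CCC=O | intermediate
12 | lithium enolate of ester 3 | [Li+].COC([O-])=C[C@@H](O[Si](C)(C)C(C)(C)C)CO[Si](C)(C)C(C)(C)C | intermediate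
13 | methyl (3R)-3,4-bis(tert-butyldimethylsilyloxy)-2-[(E)-1,6-dihydroxy-4-{[(4-methoxybenzyl)oxy]methyl}hex-4-en-1-yl]butanoate (epimers at C1 and C10) | OC/C=C(/COCc1ccc(OC)cc1)CCC(O)C(C(=O)OC)[C@@H](O[Si](C)(C)C(C)(C)C)CO[Si](C)(C)C(C)(C)C | intermediate
14 | diacetate of 13 (acetates at O1 and O6) | CC(=O)OC/C=C(/COCc1ccc(OC)cc1)CCC(OC(C)=O)C(C(=O)OC)[C@@H](O[Si](C)(C)C(C)(C)C)CO[Si](C)(C)C(C)(C)C | intermediate
15 | methyl (2E,6E)-8-acetoxy-2-[(1R)-1,2-bis(tert-butyldimethylsilyloxy)ethyl]-6-{[(4-methoxybenzyl)oxy]methyl}octa-2,6-dienoate | CC(=O)OC/C=C(/COCc1ccc(OC)cc1)CC/C=C(/C(=O)OC)[C@@H](O[Si](C)(C)C(C)(C)C)CO[Si](C)(C)C(C)(C)C | intermediate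
16 | methyl (2E,6E)-2-[(1R)-1,2-bis(tert-butyldimethylsilyloxy)ethyl]-8-hydroxy-6-{[(4-methoxybenzyl)oxy]methyl}octa-2,6-dienoate | OC/C=C(/COCc1ccc(OC)cc1)CC/C=C(/C(=O)OC)[C@@H](O[Si](C)(C)C(C)(C)C)CO[Si](C)(C)C(C)(C)C | intermediate
17 | methyl (2E,6E)-2-[(1R)-1,2-bis(tert-butyldimethylsilyloxy)ethyl]-6-{[(4-methoxybenzyl)oxy]methyl}-8-oxoocta-2,6-dienoate | O=C/C=C(/COCc1ccc(OC)cc1)CC/C=C(/C(=O)OC)[C@@H](O[Si](C)(C)C(C)(C)C)CO[Si](C)(C)C(C)(C)C | intermediate
18 | methyl propiolate | C#CC(=O)OC | starting material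
19 | methylzinc alkynylide of methyl propiolate | C[Zn]C#CC(=O)OC | intermediate
20 | dimethyl (4R,5E,9E)-10-[(1R)-1,2-bis(tert-butyldimethylsilyloxy)ethyl]-4-hydroxy-6-{[(4-methoxybenzyl)oxy]methyl}undeca-5,9-dien-2-ynedioate | COC(=O)C#C[C@H](O)/C=C(/COCc1ccc(OC)cc1)CC/C=C(/C(=O)OC)[C@@H](O[Si](C)(C)C(C)(C)C)CO[Si](C)(C)C(C)(C)C | intermediate
21 | (Z)-γ-hydroxy enoate from semi-reduction of 20 (C7=C11 cis, same configuration at C6 and C9) | COC(=O)/C=C\[C@H](O)/C=C(/COCc1ccc(OC)cc1)CC/C=C(/C(=O)OC)[C@@H](O[Si](C)(C)C(C)(C)C)CO[Si](C)(C)C(C)(C)C | intermediate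
22 | methyl (2E,6E)-2-[(1R)-1,2-bis(tert-butyldimethylsilyloxy)ethyl]-6-{[(4-methoxybenzyl)oxy]methyl}-7-[(2S)-5-oxo-2,5-dihydrofuran-2-yl]hepta-2,6-dienoate | O=C1C=C[C@H](O1)/C=C(/COCc2ccc(OC)cc2)CC/C=C(/C(=O)OC)[C@@H](O[Si](C)(C)C(C)(C)C)CO[Si](C)(C)C(C)(C)C | intermediate
23 | methyl (2E,6E)-2-[(1R)-1-(tert-butyldimethylsilyloxy)-2-hydroxyethyl]-6-{[(4-methoxybenzyl)oxy]methyl}-7-[(2S)-5-oxo-2,5-dihydrofuran-2-yl]hepta-2,6-dienoate | O=C1C=C[C@H](O1)/C=C(/COCc2ccc(OC)cc2)CC/C=C(/C(=O)OC)[C@@H](O[Si](C)(C)C(C)(C)C)CO | intermediate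
24 | methyl (2E,6E)-2-[(1R)-1-(tert-butyldimethylsilyloxy)-2-oxoethyl]-6-{[(4-methoxybenzyl)oxy]methyl}-7-[(2S)-5-oxo-2,5-dihydrofuran-2-yl]hepta-2,6-dienoate (butenolide aldehyde, key-step precursor) | O=C1C=C[C@H](O1)/C=C(/COCc2ccc(OC)cc2)CC/C=C(/C(=O)OC)[C@@H](O[Si](C)(C)C(C)(C)C)C=O | intermediate
25 | ten-membered hydroxy lactone (ring C1–C10 with C1=C10 and C4=C5 both cis in the ring; 6,12-lactone trans-fused at C6/C7; C8 OH; C9 OTBS; C10 CO2Me; C4 CH2OPMB; H7, H8 and H9 on one face, H6 on the other; 6R,7R,8S,9R) | O[C@H]1[C@H]2CC(=O)O[C@@H]2/C=C(/COCc3ccc(OC)cc3)CC/C=C(/C(=O)OC)[C@H]1O[Si](C)(C)C(C)(C)C | intermediate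
26 | O8 triethylsilyl ether of 25 (configuration unchanged) | CC[Si](CC)(CC)O[C@H]1[C@H]2CC(=O)O[C@@H]2/C=C(/COCc3ccc(OC)cc3)CC/C=C(/C(=O)OC)[C@H]1O[Si](C)(C)C(C)(C)C | intermediate
27 | lithium enolate of lactone 26 (C11=C12 enolate) | [Li+].CC[Si](CC)(CC)O[C@H]1[C@H]2C=C([O-])O[C@@H]2/C=C(/COCc3ccc(OC)cc3)CC/C=C(/C(=O)OC)[C@H]1O[Si](C)(C)C(C)(C)C | intermediate
28 | Mannich base: 11-(dimethylaminomethyl) derivative of 26 (C11 epimers) | CC[Si](CC)(CC)O[C@H]1[C@H]2C(CN(C)C)C(=O)O[C@@H]2/C=C(/COCc3ccc(OC)cc3)CC/C=C(/C(=O)OC)[C@H]1O[Si](C)(C)C(C)(C)C | intermediate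
29 | trimethylammonium iodide of 28 | CC[Si](CC)(CC)O[C@H]1[C@H]2C(C[N+](C)(C)C)C(=O)O[C@@H]2/C=C(/COCc3ccc(OC)cc3)CC/C=C(/C(=O)OC)[C@H]1O[Si](C)(C)C(C)(C)C.[I-] | intermediate
30 | α-methylene lactone (C11=C13) with O8 TES, O9 TBS and C15 PMB ethers | CC[Si](CC)(CC)O[C@H]1[C@H]2C(=C)C(=O)O[C@@H]2/C=C(/COCc3ccc(OC)cc3)CC/C=C(/C(=O)OC)[C@H]1O[Si](C)(C)C(C)(C)C | intermediate
31 | α-methylene lactone with free C8 hydroxyl, O9 TBS and C15 PMB ethers | O[C@H]1[C@H]2C(=C)C(=O)O[C@@H]2/C=C(/COCc3ccc(OC)cc3)CC/C=C(/C(=O)OC)[C@H]1O[Si](C)(C)C(C)(C)C | intermediate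
32 | O8 methacrylate of 31 | C=C(C)C(=O)O[C@H]1[C@H]2C(=C)C(=O)O[C@@H]2/C=C(/COCc3ccc(OC)cc3)CC/C=C(/C(=O)OC)[C@H]1O[Si](C)(C)C(C)(C)C | intermediate
33 | O8 methacrylate with free C9 hydroxyl and C15 PMB ether | C=C(C)C(=O)O[C@H]1[C@H]2C(=C)C(=O)O[C@@H]2/C=C(/COCc3ccc(OC)cc3)CC/C=C(/C(=O)OC)[C@H]1O | intermediate
34 | O8 methacrylate, O9 acetate, C15 PMB ether | C=C(C)C(=O)O[C@H]1[C@H]2C(=C)C(=O)O[C@@H]2/C=C(/COCc3ccc(OC)cc3)CC/C=C(/C(=O)OC)[C@H]1OC(C)=O | intermediate
35 | CNP0179134.4 (6R,7S,8S,9R; 8-methacrylate, 9-acetate, 15-hydroxy, 14-methyl ester, α-methylene 6,12-lactone) | C=C(C)C(=O)O[C@H]1[C@H]2C(=C)C(=O)O[C@@H]2/C=C(/CO)CC/C=C(/C(=O)OC)[C@H]1OC(C)=O | target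

Total step count: 22. Longest linear sequence: 20 steps (steps 3 to 22, from but-2-yne-1,4-diol); the two-step malate branch joins at step 7.

Steps most likely to fail

Step 15. The slow medium-ring closure may lose to pinacol coupling, to simple reduction of the aldehyde or to reductive opening of the butenolide. The ketyl may also add to the wrong face of C7 or give the C8 epimer, and the O8 samarium alkoxide may attack the C12 or C14 carbonyl.

Step 17. The amide base may deprotonate the γ-positions of the C14 enoate (C2 or C9) or add to it in conjugate fashion instead of enolising the lactone. The fallback sets out from 26 and returns at 28. Soft enolisation with Me3SiOTf and Et3N in CH2Cl2 gives the silyl ketene acetal F1. Eschenmoser's salt alkylates it in CH2Cl2 at rt (Mukaiyama–Mannich reaction) without any strong base to give Mannich base 28. Quaternisation and elimination then follow as in step 17.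

Step 11. The β,β-disubstituted (E)-enal may give poor facial discrimination, and the long reaction may erode the C4=C5 geometry through reversible conjugate addition. The fallback sets out from 17 and returns at 20. LiC≡CCO2Me (from 18 and LiN(SiMe3)2, THF, −78 °C) adds within minutes to give the racemic carbinol F2. MnO2 oxidises it to the ynone F3. (R)-Alpine-Borane then reduces F3, with the alkynyl group acting as the small substituent, to the 6R carbinol 20 (Midland reduction, known for 4-oxo-2-ynoates).

Further compounds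
F1 | step 17 | trimethylsilyl ketene acetal of lactone 26 | CC[Si](CC)(CC)O[C@H]1[C@H]2C=C(O[Si](C)(C)C)O[C@@H]2/C=C(/COCc3ccc(OC)cc3)CC/C=C(/C(=O)OC)[C@H]1O[Si](C)(C)C(C)(C)C
F2 | step 11 | racemic C6 carbinol (20 without defined configuration at C6) | COC(=O)C#CC(O)/C=C(/COCc1ccc(OC)cc1)CC/C=C(/C(=O)OC)[C@@H](O[Si](C)(C)C(C)(C)C)CO[Si](C)(C)C(C)(C)C
F3 | step 11 | C6 ynone | COC(=O)C#CC(=O)/C=C(/COCc1ccc(OC)cc1)CC/C=C(/C(=O)OC)[C@@H](O[Si](C)(C)C(C)(C)C)CO[Si](C)(C)C(C)(C)C
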